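The oxolane of the target holds the ring A benzylic carbon C7' on the quaternary carbinol C8', on the same face as the C9 hydroxymethyl group on C8. A bond from C7' to O9 would therefore complete a cis-fused 3,7-dioxabicyclo[3.3.0]octane. The plan disconnects C7'–C8' inside this temporary bicycle. The precursor is a (4R,5S)-5-aryl-4-[(arylmethoxy)methyl]oxolan-3-one whose O9 already carries the ring A benzyl group and whose ring B is deactivated as a mesylate. Its Norrish–Yang photocyclisation forges that bond, the second ring and the C8' stereocentre in one operation. Ionic hydrogenolysis of C7'–O9 then releases the olivil core, and an auxiliary-controlled syn-aldol adds the threo arylglycerol arm.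

Key step: step 10

Labels: the oxolane is O, C7 (bears ring B), C8 (bears C9H2–O9), C8' (carbinol) and C9'. C7' links C8' to ring A. Ring C, C7'', C8'' and C9'' form the arylglycerol arm on the ring B oxygen.

Assumption: 19 is carried on as its mixture of C7' epimers (C7' is left undefined in its SMILES), because step 11 turns this carbon into a CH2 group.

Step 1
Reactants: 1 4-benzyloxy-3-methoxybenzyl alcohol; 2 methyl acrylate
Product: 4 3-[(4-benzyloxy-3-methoxyphenyl)methoxy]propanoic acid, via methyl ester 3 (not isolated)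
Conditions: NaH (0.1 equiv), THF, 0 °C to rt; then LiOH, H2O, rt; HCl to pH 3
Reagents that add atoms: lithium hydroxide, [Li+].[OH-]
Why: Alkoxide-catalysed oxa-Michael addition of a primary benzylic alcohol to an acrylate followed by saponification in the same flask is routine chemistry, transesterified by-products converge on the same acid, and unreacted 1 is removed by acid–base extraction.

Step 2
Reactants: 4 3-[(4-benzyloxy-3-methoxyphenyl)methoxy]propanoic acid; 5 (S)-4-benzyl-2-oxazolidinone
Product: 7 (S)-4-benzyl-3-{3-[(4-benzyloxy-3-methoxyphenyl)methoxy]propanoyl}oxazolidin-2-one, via mixed pivalic anhydride 6 (not isolated)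
Conditions: t-BuCOCl, Et3N, THF, −20 °C; then LiCl, 5, rt
Reagents that add atoms: pivaloyl chloride, CC(C)(C)C(=O)Cl (its atoms stay only in 6)
Why: N-Acylation of the oxazolidinone through the mixed pivalic anhydride under LiCl activation avoids strong base and acid chlorides, so the acid-labile electron-rich benzylic ether and the β-alkoxy acyl chain should stay intact.

Step 3
Reactants: 8 vanillin
Product: 9 4-formyl-2-methoxyphenyl methanesulfonate (O-mesylvanillin)
Conditions: MeSO2Cl, Et3N, CH2Cl2, 0 °C
Reagents that add atoms: methanesulfonyl chloride, CS(=O)(=O)Cl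
Why: Sulfonylation of the phenol is straightforward, and the mesylate is preferred to an aryl carboxylate because it should survive the hydroperoxide of step 6, cannot undergo a photo-Fries acyl shift in step 10 and withdraws electron density from ring B for step 11.

Step 4
Reactants: 7 (S)-4-benzyl-3-{3-[(4-benzyloxy-3-methoxyphenyl)methoxy]propanoyl}oxazolidin-2-one; 9 O-mesylvanillin
Product: 11 anti-aldol adduct (S)-4-benzyl-3-[(2R,3S)-2-{[(4-benzyloxy-3-methoxyphenyl)methoxy]methyl}-3-hydroxy-3-(3-methoxy-4-mesyloxyphenyl)propanoyl]oxazolidin-2-one, via trimethylsilyl ether 10 (not isolated)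
Conditions: MgCl2 (0.2 equiv), Et3N, Me3SiCl, EtOAc, rt; then CF3CO2H (cat.), MeOH, rt
Reagents that add atoms: chlorotrimethylsilane, C[Si](C)(C)Cl (its atoms stay only in 10)
Why: In this magnesium-halide-catalysed anti-aldol of an N-acyloxazolidinone with a non-enolisable aromatic aldehyde, the chelated Z-enolate is attacked on the face away from the auxiliary benzyl group (C8 becomes R) through a boat-like transition state that sets the carbinol anti (C7 becomes S), silylation of the aldolate makes the addition irreversible, and the labile silyl ether is methanolysed on work-up.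

Step 5
Reactants: 11 anti-aldol adduct
Product: 12 C7 triethylsilyl ether of 11
Conditions: Et3SiOTf, 2,6-lutidine, CH2Cl2, −78 to 0 °C
Reagents that add atoms: triethylsilyl trifluoromethanesulfonate, CC[Si](CC)(CC)OS(=O)(=O)C(F)(F)F
Why: Silylation with a silyl triflate and a hindered pyridine base is standard for aldol carbinols, and the triethylsilyl ether, unlike the trimethylsilyl ether, should last through steps 6 and 7 yet leave under buffered fluoride in step 8.

Step 6
Reactants: 12 C7 triethylsilyl ether of 11
Product: 14 (2R,3S)-2-{[(4-benzyloxy-3-methoxyphenyl)methoxy]methyl}-3-(3-methoxy-4-mesyloxyphenyl)-3-(triethylsilyloxy)propanoic acid, via peroxy acid 13 (not isolated)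
Conditions: LiOH, H2O2, THF–H2O, 0 °C; Na2SO3; HCl to pH 3–4
Reagents that add atoms: hydrogen peroxide, OO
Why: Hydroperoxide cleaves the exocyclic imide carbonyl selectively and sulfite reduces the percarboxylate, while at 0 °C the aryl mesylate, the silyl ether and the α-centre C8 should be untouched, which an aryl carboxylate on ring B would not have been.

Step 7
Reactants: 14 silyloxy acid
Product: 16 (3R,4S)-1-diazo-3-{[(4-benzyloxy-3-methoxyphenyl)methoxy]methyl}-4-(3-methoxy-4-mesyloxyphenyl)-4-(triethylsilyloxy)butan-2-one, via acid chloride 15 (not isolated)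
Conditions: Me2C=C(Cl)NMe2, CH2Cl2, 0 °C; then CH2N2 (excess), Et2O, 0 °C
Reagents that add atoms: diazomethane, C=[N+]=[N-]; 1-chloro-N,N,2-trimethylprop-1-en-1-amine, CC(C)=C(Cl)N(C)C (its chlorine stays only in 15)
Why: The α-chloroenamine turns the hindered acid into its chloride without releasing HCl, which spares the silyl ether and the benzylic ether, and acylation of excess diazomethane (the diazoketone synthesis of the Arndt–Eistert sequence) adds C9' without a base able to epimerise C8.

Step 8
Reactants: 16 silyloxy diazoketone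
Product: 17 (3R,4S)-1-diazo-3-{[(4-benzyloxy-3-methoxyphenyl)methoxy]methyl}-4-hydroxy-4-(3-methoxy-4-mesyloxyphenyl)butan-2-one
Conditions: Bu4NF, AcOH (1:1), THF, 0 °C
Reagents that add atoms: none
Why: Acetic-acid-buffered fluoride removes the triethylsilyl group under essentially neutral conditions, so neither acid-induced loss of nitrogen from the diazoketone nor base-induced retro-aldol or β-elimination should intervene.

Step 9
Reactants: 17 hydroxy diazoketone
Product: 18 (4R,5S)-4-{[(4-benzyloxy-3-methoxyphenyl)methoxy]methyl}-5-(3-methoxy-4-mesyloxyphenyl)oxolan-3-one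
Conditions: Rh2(OAc)4 (1 mol %), CH2Cl2, rt, slow addition of 17
Reagents that add atoms: none
Why: Intramolecular O–H insertion of the dirhodium carbenoid closes the five-membered oxolan-3-one (O–C9' bond) under neutral conditions that leave C7 and C8 untouched, and proton transfer makes capture by the free hydroxyl group irreversible, so it should win over reversible ylide formation at the ether oxygen O9.

Step 10
Reactants: 18 (4R,5S)-4-{[(4-benzyloxy-3-methoxyphenyl)methoxy]methyl}-5-(3-methoxy-4-mesyloxyphenyl)oxolan-3-one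
Product: 19 cis-fused (7S,8R,8'S)-2-(4-benzyloxy-3-methoxyphenyl)-6-(3-methoxy-4-mesyloxyphenyl)-3,7-dioxabicyclo[3.3.0]octan-1-ol (both C7' epimers)
Conditions: hν (medium-pressure Hg lamp, Pyrex filter, λ > 300 nm), degassed benzene, 5 mM, rt
Reagents that add atoms: none
Why: Light above 300 nm is absorbed only by the n,π* band of the C8' ketone; because the γ-position of the C9 arm is the oxygen O9 and offers no hydrogen, the excited carbonyl oxygen takes a C7' hydrogen, which is both benzylic and α to oxygen, through a seven-membered transition state (1,6-hydrogen transfer), and the resulting 1,5-biradical (hydroxy-substituted C8', benzylic C7') couples. The closest known reaction type is the Norrish–Yang cyclisation of β-alkoxy ketones to oxolan-3-ols, which is documented for 4-[(arylmethoxy)methyl]oxolan-3-ones giving bridgehead-hydroxy furofurans. The one new ring (C7', C8', C8, C9, O9) closes by recombination of the two radical centres of the 1,5-biradical, not by attack on a π bond. C8' is controlled by the three-atom tether C8–C9–O9: only the cis-fused bicyclo[3.3.0]octane is within reach, so C7' bonds to the face of C8' that carries C9 and the hydroxyl group ends up trans to C9 (8'S), while C7' arises as an epimer mixture that step 11 erases and C7 and C8 are not touched. The step needs δ-hydrogen abstraction to outrun α-cleavage of the cyclic ketone and any photochemistry of the arenes; the doubly activated C7'–H bonds, the absence of γ-hydrogens, the Pyrex cut-off, high dilution with exclusion of oxygen, and a ring B mesylate in place of a photolabile aryl ester are meant to secure this.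

Step 11
Reactants: 19 bridgehead-hydroxy furofuran
Product: 20 (3S,4R,5S)-3-[(4-benzyloxy-3-methoxyphenyl)methyl]-4-(hydroxymethyl)-5-(3-methoxy-4-mesyloxyphenyl)oxolan-3-ol
Conditions: Et3SiH (5 equiv), BF3·OEt2, CH2Cl2, −78 to −40 °C; aq NaHCO3
Reagents that add atoms: none
Why: In this ionic hydrogenation of a benzylic ether, BF3 should ionise only the C7'–O9 bond because the cation is stabilised by the 4-alkoxy group of ring A whereas ring B is deactivated by its mesylate, excess silane delivers hydride at low temperature before the neighbouring carbinol can rearrange, C7' becomes CH2, and C8', C8 and C7 keep their configuration.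

Step 12
Reactants: 20 diol mesylate
Product: 21 (3S,4R,5S)-3-[(4-benzyloxy-3-methoxyphenyl)methyl]-5-(4-hydroxy-3-methoxyphenyl)-4-(hydroxymethyl)oxolan-3-ol
Conditions: NaOH (2 M aq), MeOH–THF, 50 °C; HCl to pH 6
Reagents that add atoms: none
Why: Aryl methanesulfonates are hydrolysed by warm hydroxide with S–O cleavage, and at this stage the molecule has no carbonyl group, no epimerisable centre and no other base-labile function.

Step 13
Reactants: 5 (S)-4-benzyl-2-oxazolidinone; 22 bromoacetyl bromide
Product: 24 (S)-4-benzyl-3-(bromoacetyl)oxazolidin-2-one, via lithium oxazolidinide 23 (not isolated)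
Conditions: n-BuLi, THF, −78 °C; then 22, −78 to 0 °C
Reagents that add atoms: n-butyllithium, [Li]CCCC (its lithium stays only in 23)
Why: N-Acylation of the lithiated oxazolidinone at low temperature is chemoselective for the acyl bromide over the alkyl bromide and does not touch the auxiliary stereocentre.

Step 14
Reactants: 21 ring B phenol; 24 (S)-4-benzyl-3-(bromoacetyl)oxazolidin-2-one
Product: 25 (S)-4-benzyl-3-{[4-((2S,3R,4S)-4-[(4-benzyloxy-3-methoxyphenyl)methyl]-4-hydroxy-3-(hydroxymethyl)oxolan-2-yl)-2-methoxyphenoxy]acetyl}oxazolidin-2-one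
Conditions: K2CO3, acetone, rt
Reagents that add atoms: none
Why: In this Williamson-type O-alkylation only the phenol is deprotonated by carbonate and the α-bromo imide is a very reactive SN2 partner, so the primary and tertiary alcohols should stay unchanged and the auxiliary arrives in the same operation.

Step 15
Reactants: 25 aryloxyacetyl imide diol
Product: 26 bis(triethylsilyl) ether of 25 (at O9 and at the C8' oxygen)
Conditions: Et3SiOTf (3 equiv), 2,6-lutidine, CH2Cl2, −78 to 0 °C
Reagents that add atoms: triethylsilyl trifluoromethanesulfonate, CC[Si](CC)(CC)OS(=O)(=O)C(F)(F)F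
Why: A silyl triflate with 2,6-lutidine silylates primary and hindered tertiary alcohols alike and is routinely used in the presence of N-acyloxazolidinones, which removes the two protic groups that would otherwise consume the boron triflate of step 16.

Step 16
Reactants: 26 bis(triethylsilyl) ether; 27 4-benzyloxy-3-methoxybenzaldehyde
Product: 30 syn-aldol adduct of 26 whose acyl chain is (2S,3R)-2-aryloxy-3-(4-benzyloxy-3-methoxyphenyl)-3-hydroxypropanoyl, via boron enolate 28 (not isolated), via boron aldolate 29 (not isolated)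
Conditions: Bu2BOTf, Et3N, CH2Cl2, −78 to 0 °C; 27, −78 to 0 °C; pH 7 buffer, MeOH, H2O2, 0 °C
Reagents that add atoms: dibutylboron trifluoromethanesulfonate, CCCCB(CCCC)OS(=O)(=O)C(F)(F)F (its atoms stay only in 28 and 29)
Why: In this Evans syn-aldol of an aryloxyacetyl imide, the Z-boron enolate reacts through a Zimmerman–Traxler chair on the face away from the auxiliary benzyl group with the imide dipoles opposed, which sets C8'' and C7'' together in the syn (threo) relationship and in the absolute sense required.

Step 17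
Reactants: 30 syn-aldol adduct
Product: 31 (7''R,8''R)-1,3-diol, the bis(triethylsilyl) di-O-benzyl derivative of the target
Conditions: LiBH4, MeOH (1 equiv), THF, 0 °C
Reagents that add atoms: none
Why: Reductive removal of the auxiliary by LiBH4 attacks the exocyclic imide carbonyl, turns it into the C9'' hydroxymethyl group and breaks no bond at a stereocentre, the descriptor of C8'' changing from S to R only because the substituent priorities change.

Step 18
Reactants: 31 bis(triethylsilyl) ether diol
Product: 32 di-O-benzyl ether of the target (benzyl groups on the ring A and ring C phenols)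
Conditions: Bu4NF, AcOH, THF, 0 °C to rt
Reagents that add atoms: none
Why: Buffered fluoride cleaves both triethylsilyl ethers without acid, which avoids ionisation of the now electron-rich C7–O and C7''–O benzylic bonds and hence ring closure to an aryltetralin.

Step 19
Reactants: 32 di-O-benzyl ether of the target
Product: 33 target CNP0391650.2, (7S,8R,8'S,7''R,8''R)
Conditions: H2 (1 atm), 10% Pd/C, EtOAc–EtOH, rt, stopped once both benzyl groups are gone
Reagents that add atoms: none
Why: Hydrogenolysis of aryl benzyl ethers over palladium on carbon under neutral conditions at atmospheric pressure is much faster than cleavage of the cyclic benzylic ether C7–O or of the secondary benzylic alcohol at C7'', so both phenols should be freed with all five stereocentres intact.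

Compound list
1 | 4-benzyloxy-3-methoxybenzyl alcohol | COc1cc(CO)ccc1OCc1ccccc1 | starting material
2 | methyl acrylate | COC(=O)C=C | starting material
3 | methyl 3-[(4-benzyloxy-3-methoxyphenyl)methoxy]propanoate | COC(=O)CCOCc1ccc(OCc2ccccc2)c(OC)c1 | intermediate
4 | 3-[(4-benzyloxy-3-methoxyphenyl)methoxy]propanoic acid | OC(=O)CCOCc1ccc(OCc2ccccc2)c(OC)c1 | intermediate
5 | (S)-4-benzyl-2-oxazolidinone | O=C1OC[C@H](Cc2ccccc2)N1 | starting material
6 | mixed pivalic anhydride of 4 | CC(C)(C)C(=O)OC(=O)CCOCc1ccc(OCc2ccccc2)c(OC)c1 | intermediate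
7 | (S)-4-benzyl-3-{3-[(4-benzyloxy-3-methoxyphenyl)methoxy]propanoyl}oxazolidin-2-one | O=C1OC[C@H](Cc2ccccc2)N1C(=O)CCOCc1ccc(OCc2ccccc2)c(OC)c1 | intermediate
8 | vanillin | COc1cc(C=O)ccc1O | starting material
9 | 4-formyl-2-methoxyphenyl methanesulfonate | COc1cc(C=O)ccc1OS(C)(=O)=O | intermediate
10 | trimethylsilyl ether of anti-aldol adduct 11 | O=C1OC[C@H](Cc2ccccc2)N1C(=O)[C@H](COCc1ccc(OCc2ccccc2)c(OC)c1)[C@H](O[Si](C)(C)C)c1ccc(OS(C)(=O)=O)c(OC)c1 | intermediate
11 | anti-aldol adduct, acyl chain (2R,3S), auxiliary (S) | O=C1OC[C@H](Cc2ccccc2)N1C(=O)[C@H](COCc1ccc(OCc2ccccc2)c(OC)c1)[C@H](O)c1ccc(OS(C)(=O)=O)c(OC)c1 | intermediate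
12 | C7 triethylsilyl ether of 11 | O=C1OC[C@H](Cc2ccccc2)N1C(=O)[C@H](COCc1ccc(OCc2ccccc2)c(OC)c1)[C@H](O[Si](CC)(CC)CC)c1ccc(OS(C)(=O)=O)c(OC)c1 | intermediate
13 | (2R,3S)-peroxy acid corresponding to 14 | OOC(=O)[C@H](COCc1ccc(OCc2ccccc2)c(OC)c1)[C@H](O[Si](CC)(CC)CC)c1ccc(OS(C)(=O)=O)c(OC)c1 | intermediate
14 | (2R,3S)-2-{[(4-benzyloxy-3-methoxyphenyl)methoxy]methyl}-3-(3-methoxy-4-mesyloxyphenyl)-3-(triethylsilyloxy)propanoic acid | OC(=O)[C@H](COCc1ccc(OCc2ccccc2)c(OC)c1)[C@H](O[Si](CC)(CC)CC)c1ccc(OS(C)(=O)=O)c(OC)c1 | intermediate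
15 | acid chloride of 14 | ClC(=O)[C@H](COCc1ccc(OCc2ccccc2)c(OC)c1)[C@H](O[Si](CC)(CC)CC)c1ccc(OS(C)(=O)=O)c(OC)c1 | intermediate
16 | (3R,4S)-silyloxy diazoketone | [N-]=[N+]=CC(=O)[C@H](COCc1ccc(OCc2ccccc2)c(OC)c1)[C@H](O[Si](CC)(CC)CC)c1ccc(OS(C)(=O)=O)c(OC)c1 | intermediate
17 | (3R,4S)-hydroxy diazoketone | [N-]=[N+]=CC(=O)[C@H](COCc1ccc(OCc2ccccc2)c(OC)c1)[C@H](O)c1ccc(OS(C)(=O)=O)c(OC)c1 | intermediate
18 | (4R,5S)-4-{[(4-benzyloxy-3-methoxyphenyl)methoxy]methyl}-5-(3-methoxy-4-mesyloxyphenyl)oxolan-3-one | O=C1CO[C@H](c2ccc(OS(C)(=O)=O)c(OC)c2)[C@H]1COCc1ccc(OCc2ccccc2)c(OC)c1 | intermediate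
19 | cis-fused (7S,8R,8'S)-bridgehead-hydroxy furofuran, C7' epimers | COc1cc(C3[C@@]2(O)CO[C@H](c4ccc(OS(C)(=O)=O)c(OC)c4)[C@H]2CO3)ccc1OCc1ccccc1 | intermediate
20 | (3S,4R,5S)-3-[(4-benzyloxy-3-methoxyphenyl)methyl]-4-(hydroxymethyl)-5-(3-methoxy-4-mesyloxyphenyl)oxolan-3-ol | COc1cc(C[C@@]2(O)CO[C@H](c3ccc(OS(C)(=O)=O)c(OC)c3)[C@H]2CO)ccc1OCc1ccccc1 | intermediate
21 | (3S,4R,5S)-3-[(4-benzyloxy-3-methoxyphenyl)methyl]-5-(4-hydroxy-3-methoxyphenyl)-4-(hydroxymethyl)oxolan-3-ol | COc1cc(C[C@@]2(O)CO[C@H](c3ccc(O)c(OC)c3)[C@H]2CO)ccc1OCc1ccccc1 | intermediate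
22 | bromoacetyl bromide | O=C(Br)CBr | starting material
23 | lithium salt of 5 | [Li+].O=C1OC[C@H](Cc2ccccc2)[N-]1 | intermediate
24 | (S)-4-benzyl-3-(bromoacetyl)oxazolidin-2-one | O=C1OC[C@H](Cc2ccccc2)N1C(=O)CBr | intermediate
25 | ring B aryloxyacetyl imide of 21 | COc1cc(C[C@@]2(O)CO[C@H](c3ccc(OCC(=O)N4[C@@H](Cc5ccccc5)COC4=O)c(OC)c3)[C@H]2CO)ccc1OCc1ccccc1 | intermediate
26 | bis(triethylsilyl) ether of 25 | COc1cc(C[C@@]2(O[Si](CC)(CC)CC)CO[C@H](c3ccc(OCC(=O)N4[C@@H](Cc5ccccc5)COC4=O)c(OC)c3)[C@H]2CO[Si](CC)(CC)CC)ccc1OCc1ccccc1 | intermediate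
27 | 4-benzyloxy-3-methoxybenzaldehyde | COc1cc(C=O)ccc1OCc1ccccc1 | starting material
28 | Z-dibutylboron enolate of 26 | COc1cc(C[C@@]2(O[Si](CC)(CC)CC)CO[C@H](c3ccc(O/C=C(\OB(CCCC)CCCC)N4[C@@H](Cc5ccccc5)COC4=O)c(OC)c3)[C@H]2CO[Si](CC)(CC)CC)ccc1OCc1ccccc1 | intermediate
29 | dibutylboron aldolate of 30 | COc1cc(C[C@@]2(O[Si](CC)(CC)CC)CO[C@H](c3ccc(O[C@H](C(=O)N4[C@@H](Cc5ccccc5)COC4=O)[C@H](OB(CCCC)CCCC)c4ccc(OCc5ccccc5)c(OC)c4)c(OC)c3)[C@H]2CO[Si](CC)(CC)CC)ccc1OCc1ccccc1 | intermediate
30 | syn-aldol adduct, acyl chain (2S,3R) | COc1cc(C[C@@]2(O[Si](CC)(CC)CC)CO[C@H](c3ccc(O[C@H](C(=O)N4[C@@H](Cc5ccccc5)COC4=O)[C@H](O)c4ccc(OCc5ccccc5)c(OC)c4)c(OC)c3)[C@H]2CO[Si](CC)(CC)CC)ccc1OCc1ccccc1 | intermediate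
31 | (7''R,8''R)-diol, bis(triethylsilyl) di-O-benzyl derivative of the target | COc1cc(C[C@@]2(O[Si](CC)(CC)CC)CO[C@H](c3ccc(O[C@H](CO)[C@H](O)c4ccc(OCc5ccccc5)c(OC)c4)c(OC)c3)[C@H]2CO[Si](CC)(CC)CC)ccc1OCc1ccccc1 | intermediate
32 | di-O-benzyl ether of the target | COc1cc(C[C@@]2(O)CO[C@H](c3ccc(O[C@H](CO)[C@H](O)c4ccc(OCc5ccccc5)c(OC)c4)c(OC)c3)[C@H]2CO)ccc1OCc1ccccc1 | intermediate
33 | CNP0391650.2 | COc1cc(C[C@@]2(O)CO[C@H](c3ccc(O[C@H](CO)[C@H](O)c4ccc(O)c(OC)c4)c(OC)c3)[C@H]2CO)ccc1O | target

Total step count: 19. Longest linear sequence: 17 steps (steps 1, 2, 4 to 12 and 14 to 19). Steps 3 and 13 are side branches.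

Steps most likely to fail

Step 10. α-Cleavage of the excited cyclic ketone followed by decarbonylation, return of the hydrogen within the biradical, or secondary photolysis of the product may outrun the cyclisation.
- The fallback sets out from 18 and builds the same carbinol by ground-state chemistry. Non-basic methylenation (Cp2TiMe2, toluene, 70 °C) gives the 3-methylideneoxolane F1.
- Epoxidation (mCPBA, NaHCO3, CH2Cl2, 0 °C) should occur anti to the neighbouring C9 arm. This gives the spiro-epoxide F2 with its oxygen on the face that the target needs.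
- Commercial 1-benzyloxy-4-bromo-2-methoxybenzene and Mg give the aryl Grignard reagent F3. It opens F2 at the CH2 terminus under CuI catalysis (THF, −40 °C) to the tertiary alcohol F4.
- In F4 the arylmethyl group on O9 is only a protecting group. DDQ in wet CH2Cl2 removes it, and the sequence comes back to the route at 20.

Step 11. Migration of a ring bond from the carbinol carbon to the cationic C7' (semipinacol shift), or ionisation at the wrong benzylic position, may compete with hydride delivery.
- The fallback sets out from 19 and separates bond cleavage from reduction. Thiophenol with BF3·OEt2 (CH2Cl2, −78 °C) intercepts the C7' cation far faster than a silane and gives the C7' phenyl sulfide F5.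
- Bu3SnH with AIBN (toluene, 90 °C) then replaces sulfur by hydrogen in a radical chain that involves no cation. This comes back to the route at 20.

Step 4. β-Elimination of the arylmethoxide from the magnesium enolate, driven by the silyl chloride, or loss of facial and anti selectivity through chelation of magnesium by O9, may spoil the catalytic aldol.
- The fallback sets out from 7 and replaces catalytic soft enolisation by a preformed enolate of a type known to tolerate β-alkoxy imides. Bu2BOTf and i-Pr2NEt (CH2Cl2, 0 °C) give the Z-dibutylboron enolate F6.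
- F6 is added at −78 °C to aldehyde 9 that has been pre-mixed with Et2AlCl. The boron stays chelated by the oxazolidinone carbonyl, so the same enolate face reacts.
- The open transition state with the Lewis-acid-bound aldehyde gives the anti relationship. Oxidative work-up comes back to the route at 11.

Further compounds
F1 | step 10 | 3-methylideneoxolane, C7 and C8 as in 18 | C=C1CO[C@H](c2ccc(OS(C)(=O)=O)c(OC)c2)[C@H]1COCc1ccc(OCc2ccccc2)c(OC)c1
F2 | step 10 | spiro-epoxide at C8' with oxygen trans to the C9 arm | C3O[C@@]32CO[C@H](c4ccc(OS(C)(=O)=O)c(OC)c4)[C@H]2COCc1ccc(OCc2ccccc2)c(OC)c1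
F3 | step 10 | 4-benzyloxy-3-methoxyphenylmagnesium bromide | COc1cc([Mg]Br)ccc1OCc1ccccc1
F4 | step 10 | tertiary alcohol, 20 with O9 still carrying the 4-benzyloxy-3-methoxybenzyl group | COc1cc(C[C@@]2(O)CO[C@H](c3ccc(OS(C)(=O)=O)c(OC)c3)[C@H]2COCc2ccc(OCc3ccccc3)c(OC)c2)ccc1OCc1ccccc1
F5 | step 11 | C7' phenyl sulfide of 20, C7' epimers | COc1cc(C(Sc3ccccc3)[C@@]2(O)CO[C@H](c3ccc(OS(C)(=O)=O)c(OC)c3)[C@H]2CO)ccc1OCc1ccccc1
F6 | step 4 | Z-dibutylboron enolate of 7 | CCCCB(CCCC)O/C(=C\COCc1ccc(OCc2ccccc2)c(OC)c1)N1[C@@H](Cc2ccccc2)COC1=O
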